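**Retrosynthetic overview**
1. The tetronic acid ring is made last, by Dieckmann closure of an acyclic (S)-α-propanoyloxy methyl ester, so the acidic enol never needs a protecting group; both furan rings are bought intact.
2. Key disconnection: the C(sp2)–C(sp3) bond between the terminal triene CH and the CH2 two carbons away from C4 of the 2,4-disubstituted furan, giving (E)-alkenyl iodide 22 and redox-active ester 9, joined by Ni-electrocatalytic decarboxylative alkenylation (two electrophiles, no organometallic fragment).
3. Enabling feature: the CH2–CH2 tether on furan C4 ends in a primary, unstabilised carbon that can carry CO2H as a traceless radical precursor, and the triene ends in a C(CH3)=CH unit whose CH can carry iodine with E geometry fixed by syn-methylalumination of a terminal alkyne.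
4. Iodide arm: enynol 10 → carboalumination/iodination → oxidation/Wittig → trienyl bromide 17 → alkylation of a chiral glycolate (sets the only stereocentre) → hydroxy ester → propanoate 22.
5. Acid arm: 3-furyllithium + 4-bromofuran-2-carbaldehyde → deoxygenation → Negishi homoenolate coupling → acid → N-hydroxyphthalimide ester 9.

Key step: step 13

Remark: the butane-2,3-diacetal glycolate 18 and enynol 10 are taken as purchasable, and the tetronic acid is written as its 4-hydroxy enol tautomer, as in the target SMILES.

**Route**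

Step 1
Reactants: 1 3-bromofuran; 2 4-bromofuran-2-carbaldehyde
Product: 4 (4-bromofuran-2-yl)(furan-3-yl)methanol (racemic), via furan-3-yllithium 3 (not isolated)
Conditions: n-BuLi, THF, −78 °C; then 2, −78 °C; aq. NH4Cl
Reagents that add atoms: n-butyllithium [Li]CCCC (lithium of 3)
Why: Bromine–lithium exchange at −78 °C gives 3-furyllithium without isomerisation to the 2-lithio species, and its 1,2-addition to the aldehyde should outrun exchange with the ring bromide of 2; the carbinol centre is racemic and is erased in step 2.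

Step 2
Reactants: 4 (4-bromofuran-2-yl)(furan-3-yl)methanol
Product: 5 4-bromo-2-(furan-3-ylmethyl)furan
Conditions: Et3SiH, TFA, CH2Cl2, −20 → 0 °C
Reagents that add atoms: none
Why: Ionic hydrogenation, in which TFA ionises the doubly heteroaryl-stabilised carbinol and Et3SiH should trap the cation with hydride at low temperature before the furans oligomerise, leaving the ring C–Br bond untouched.

Step 3
Reactants: 5 4-bromo-2-(furan-3-ylmethyl)furan; 6 (3-ethoxy-3-oxopropyl)zinc bromide
Product: 7 ethyl 3-[5-(furan-3-ylmethyl)furan-3-yl]propanoate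
Conditions: Pd(OAc)2 (cat.), SPhos (cat.), THF, 50 °C
Reagents that add atoms: none
Why: Negishi cross-coupling of a heteroaryl bromide with a primary alkylzinc homoenolate under a dialkylbiarylphosphine–Pd catalyst, where reductive elimination should outrun β-hydride elimination and the zinc reagent tolerates its own ester.

Step 4
Reactants: 7 ethyl 3-[5-(furan-3-ylmethyl)furan-3-yl]propanoate
Product: 8 3-[5-(furan-3-ylmethyl)furan-3-yl]propanoic acid
Conditions: LiOH, THF/H2O, rt; then 1 M HCl to pH 3, 0 °C
Reagents that add atoms: lithium hydroxide [Li+].[OH-]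
Why: Saponification of an unhindered ethyl ester, with brief cold acidification to spare the acid-sensitive alkylfurans.

Step 5
Reactants: 8 3-[5-(furan-3-ylmethyl)furan-3-yl]propanoic acid
Product: 9 1,3-dioxoisoindolin-2-yl 3-[5-(furan-3-ylmethyl)furan-3-yl]propanoate
Conditions: N-hydroxyphthalimide, DIC, DMAP (cat.), CH2Cl2, rt
Reagents that add atoms: N-hydroxyphthalimide ON1C(=O)c2ccccc2C1=O
Why: Steglich-type carbodiimide esterification should give the bench-stable redox-active ester.

Step 6
Reactants: 10 (E)-pent-2-en-4-yn-1-ol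
Product: 12 (2E,4E)-5-iodo-4-methylpenta-2,4-dien-1-ol, via alkenyldimethylalane 11 (not isolated)
Conditions: Me3Al, Cp2ZrCl2 (cat.), CH2Cl2, 0 °C → rt; then I2, THF, −30 → 0 °C; aq. Na2S2O3/NaHCO3
Reagents that add atoms: trimethylaluminium C[Al](C)C; iodine II
Why: Zirconium-catalysed Negishi carboalumination adds methyl and aluminium syn across the terminal alkyne (Al on the terminal carbon), and iodinolysis of the C–Al bond with retention should fix the 4E geometry while the 2E alkene is carried through.

Step 7
Reactants: 12 (2E,4E)-5-iodo-4-methylpenta-2,4-dien-1-ol; 13 ethyl 2-(triphenyl-λ5-phosphanylidene)propanoate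
Product: 15 ethyl (2E,4E,6E)-7-iodo-2,6-dimethylhepta-2,4,6-trienoate, via dienal 14 (not isolated)
Conditions: MnO2, CH2Cl2, rt (ylide present from the start)
Reagents that add atoms: none
Why: Tandem allylic oxidation/Wittig olefination, in which the sensitive dienal is trapped as it forms by the stabilised α-methyl ylide, which should give the (E)-2-methyl enoate.

Step 8
Reactants: 15 ethyl (2E,4E,6E)-7-iodo-2,6-dimethylhepta-2,4,6-trienoate
Product: 16 (2E,4E,6E)-7-iodo-2,6-dimethylhepta-2,4,6-trien-1-ol
Conditions: DIBAL-H, CH2Cl2, −78 °C; Rochelle salt work-up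
Reagents that add atoms: none
Why: 1,2-Reduction of the conjugated ester to the allylic alcohol at −78 °C should leave the alkenyl iodide and the triene geometry intact.

Step 9
Reactants: 16 (2E,4E,6E)-7-iodo-2,6-dimethylhepta-2,4,6-trien-1-ol
Product: 17 (1E,3E,5E)-7-bromo-1-iodo-2,6-dimethylhepta-1,3,5-triene
Conditions: CBr4, PPh3, CH2Cl2, −20 → 0 °C; used at once
Reagents that add atoms: carbon tetrabromide BrC(Br)(Br)Br
Why: Appel bromination under neutral conditions should convert the primary allylic alcohol to the bromide by SN2 at CH2 without allylic transposition.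

Step 10
Reactants: 17 (1E,3E,5E)-7-bromo-1-iodo-2,6-dimethylhepta-1,3,5-triene; 18 (5R,6R)-5,6-dimethoxy-5,6-dimethyl-1,4-dioxan-2-one
Product: 20 (3S,5R,6R)-3-[(2E,4E,6E)-7-iodo-2,6-dimethylhepta-2,4,6-trien-1-yl]-5,6-dimethoxy-5,6-dimethyl-1,4-dioxan-2-one, via lithium enolate 19 (not isolated)
Conditions: LiHMDS, THF, −78 °C; then 17, −78 → −40 °C
Reagents that add atoms: lithium bis(trimethylsilyl)amide [Li]N([Si](C)(C)C)[Si](C)(C)C (lithium of 19)
Why: Enolate alkylation of the butane-2,3-diacetal glycolate, in which the primary allylic bromide should be attacked on the enolate face anti to the axial 5-methoxy group (1,3-related to the enolate carbon), so the side chain ends up equatorial and the new C3 centre is S.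

Step 11
Reactants: 20 (3S,5R,6R)-3-[(2E,4E,6E)-7-iodo-2,6-dimethylhepta-2,4,6-trien-1-yl]-5,6-dimethoxy-5,6-dimethyl-1,4-dioxan-2-one
Product: 21 methyl (2S,4E,6E,8E)-2-hydroxy-9-iodo-4,8-dimethylnona-4,6,8-trienoate
Conditions: TMSCl, MeOH, rt
Reagents that add atoms: methanol CO
Why: Acid-catalysed methanolysis (HCl generated from TMSCl and MeOH) opens the lactone and exchanges the diacetal, which should release the α-hydroxy methyl ester without enolisation of the stereocentre.

Step 12
Reactants: 21 methyl (2S,4E,6E,8E)-2-hydroxy-9-iodo-4,8-dimethylnona-4,6,8-trienoate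
Product: 22 methyl (2S,4E,6E,8E)-9-iodo-4,8-dimethyl-2-(propanoyloxy)nona-4,6,8-trienoate
Conditions: (EtCO)2O, pyridine, DMAP (cat.), CH2Cl2, 0 °C → rt
Reagents that add atoms: propanoic anhydride CCC(=O)OC(=O)CC
Why: DMAP-catalysed O-acylation of the secondary alcohol installs the three carbons that become C2, C3 and the 3-methyl group of the butenolide, with no stereocentre touched.

Step 13
Reactants: 9 1,3-dioxoisoindolin-2-yl 3-[5-(furan-3-ylmethyl)furan-3-yl]propanoate; 22 methyl (2S,4E,6E,8E)-9-iodo-4,8-dimethyl-2-(propanoyloxy)nona-4,6,8-trienoate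
Product: 23 methyl (2S,4E,6E,8E)-11-[5-(furan-3-ylmethyl)furan-3-yl]-4,8-dimethyl-2-(propanoyloxy)undeca-4,6,8-trienoate
Conditions: NiCl2·6H2O (cat.), 2,2'-bipyridine (cat.), AgNO3 (substoich.), DMF, rt, undivided cell, Mg anode / RVC cathode, constant current; 9 in excess
Reagents that add atoms: none
Why: Ni-electrocatalytic decarboxylative alkenylation: cathodically generated low-valent (bpy)Ni adds oxidatively into the C–I bond of 22 with retention of the E geometry, single-electron reduction of 9 expels phthalimide anion and CO2 to give the primary 2-(furyl)ethyl radical, and capture of that radical at alkenyl–Ni(II) followed by reductive elimination from Ni(III) forges the CH=/CH2 bond. The closest known reaction type is the silver-assisted Ni-electrocatalytic cross-electrophile coupling of N-hydroxyphthalimide esters with (E)-trisubstituted alkenyl iodides used to assemble polyene terpenoids. No ring is closed and no stereocentre is created; the (S)-α-acyloxy ester sees no base, and the 8E geometry is carried over from the iodide. The step needs radical capture by nickel to beat radical addition to the triene or furans, which should hold because the radical is primary and unstabilised and the triene's only unhindered terminus is the one bound to nickel (the other is the fully substituted C4). It also needs the electron-rich furans to escape oxidation, which the sacrificial Mg anode should ensure by being oxidised in their place. Because both partners are electrophiles, neither fragment has to become an organometallic that the α-acyloxy ester would not survive.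

Step 14
Reactants: 23 methyl (2S,4E,6E,8E)-11-[5-(furan-3-ylmethyl)furan-3-yl]-4,8-dimethyl-2-(propanoyloxy)undeca-4,6,8-trienoate
Product: 24 (5S)-5-[(2E,4E,6E)-9-[5-(furan-3-ylmethyl)furan-3-yl]-2,6-dimethylnona-2,4,6-trien-1-yl]-4-hydroxy-3-methylfuran-2(5H)-one
Conditions: LiHMDS (excess), THF, −78 → 0 °C; then cold 1 M HCl
Reagents that add atoms: none
Why: Dieckmann (intramolecular Claisen) condensation, in which the propanoate enolate attacks the neighbouring methyl ester in a 5-exo-trig closure, methoxide is expelled and the product is held as its lithium tetronate, which should shield C5 from epimerisation so that its S configuration is that of C2 of 23.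

**Compound list**
1 | 3-bromofuran | Brc1ccoc1 | starting material
2 | 4-bromofuran-2-carbaldehyde | O=Cc1cc(Br)co1 | starting material
3 | furan-3-yllithium | [Li]c1ccoc1 | intermediate
4 | (4-bromofuran-2-yl)(furan-3-yl)methanol (racemic) | OC(c1ccoc1)c1cc(Br)co1 | intermediate
5 | 4-bromo-2-(furan-3-ylmethyl)furan | Brc1coc(Cc2ccoc2)c1 | intermediate
6 | (3-ethoxy-3-oxopropyl)zinc bromide | CCOC(=O)CC[Zn]Br | starting material
7 | ethyl 3-[5-(furan-3-ylmethyl)furan-3-yl]propanoate | CCOC(=O)CCc1coc(Cc2ccoc2)c1 | intermediate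
8 | 3-[5-(furan-3-ylmethyl)furan-3-yl]propanoic acid | OC(=O)CCc1coc(Cc2ccoc2)c1 | intermediate
9 | 1,3-dioxoisoindolin-2-yl 3-[5-(furan-3-ylmethyl)furan-3-yl]propanoate | O=C(CCc1coc(Cc2ccoc2)c1)ON1C(=O)c2ccccc2C1=O | intermediate
10 | (E)-pent-2-en-4-yn-1-ol | OC/C=C/C#C | starting material
11 | dimethylaluminium alkoxide of (2E,4E)-5-(dimethylalumanyl)-4-methylpenta-2,4-dien-1-ol | C[Al](C)OC/C=C/C(C)=C/[Al](C)C | intermediate
12 | (2E,4E)-5-iodo-4-methylpenta-2,4-dien-1-ol | OC/C=C/C(C)=C/I | intermediate
13 | ethyl 2-(triphenyl-λ5-phosphanylidene)propanoate | CCOC(=O)C(C)=P(c1ccccc1)(c1ccccc1)c1ccccc1 | starting material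
14 | (2E,4E)-5-iodo-4-methylpenta-2,4-dienal | O=C/C=C/C(C)=C/I | intermediate
15 | ethyl (2E,4E,6E)-7-iodo-2,6-dimethylhepta-2,4,6-trienoate | CCOC(=O)/C(C)=C/C=C/C(C)=C/I | intermediate
16 | (2E,4E,6E)-7-iodo-2,6-dimethylhepta-2,4,6-trien-1-ol | OC/C(C)=C/C=C/C(C)=C/I | intermediate
17 | (1E,3E,5E)-7-bromo-1-iodo-2,6-dimethylhepta-1,3,5-triene | BrC/C(C)=C/C=C/C(C)=C/I | intermediate
18 | (5R,6R)-5,6-dimethoxy-5,6-dimethyl-1,4-dioxan-2-one | O=C1CO[C@@](C)(OC)[C@](C)(OC)O1 | starting material
19 | lithium enolate of 18 | [Li]OC1=CO[C@@](C)(OC)[C@](C)(OC)O1 | intermediate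
20 | (3S,5R,6R)-3-[(2E,4E,6E)-7-iodo-2,6-dimethylhepta-2,4,6-trien-1-yl]-5,6-dimethoxy-5,6-dimethyl-1,4-dioxan-2-one | O=C1[C@H](C/C(C)=C/C=C/C(C)=C/I)O[C@@](C)(OC)[C@](C)(OC)O1 | intermediate
21 | methyl (2S,4E,6E,8E)-2-hydroxy-9-iodo-4,8-dimethylnona-4,6,8-trienoate | COC(=O)[C@@H](O)C/C(C)=C/C=C/C(C)=C/I | intermediate
22 | methyl (2S,4E,6E,8E)-9-iodo-4,8-dimethyl-2-(propanoyloxy)nona-4,6,8-trienoate | COC(=O)[C@@H](OC(=O)CC)C/C(C)=C/C=C/C(C)=C/I | intermediate
23 | methyl (2S,4E,6E,8E)-11-[5-(furan-3-ylmethyl)furan-3-yl]-4,8-dimethyl-2-(propanoyloxy)undeca-4,6,8-trienoate | COC(=O)[C@@H](OC(=O)CC)C/C(C)=C/C=C/C(C)=C/CCc1coc(Cc2ccoc2)c1 | intermediate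
24 | (5S)-5-[(2E,4E,6E)-9-[5-(furan-3-ylmethyl)furan-3-yl]-2,6-dimethylnona-2,4,6-trien-1-yl]-4-hydroxy-3-methylfuran-2(5H)-one | CC1=C(O)[C@H](C/C(C)=C/C=C/C(C)=C/CCc2coc(Cc3ccoc3)c2)OC1=O | target

**Step count**
Total: 14 steps. Longest linear sequence: 9 steps (steps 6–14, from 10).

**Steps most likely to fail**

Step 13. The primary radical may add to the conjugated triene or abstract an allylic hydrogen faster than nickel captures it, or the alkenyl–nickel species may be protodehalogenated or isomerised, costing yield and E purity. The fallback is a B-alkyl Suzuki–Miyaura coupling, which replaces the radical by a two-electron transmetalation. It sets out from 5: vinylation (vinylboronic acid pinacol ester, Pd(PPh3)4, K2CO3, dioxane/H2O, 80 °C) should give 2-(furan-3-ylmethyl)-4-vinylfuran F1. Anti-Markovnikov hydroboration with 9-BBN-H (THF, 0 °C → rt) should give 9-{2-[5-(furan-3-ylmethyl)furan-3-yl]ethyl}-9-borabicyclo[3.3.1]nonane F2. Without isolation, F2 is coupled with iodide 22 (PdCl2(dppf), AsPh3, aq. K3PO4, DMF, rt), and the route is rejoined at 23.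

Step 14. On the fully assembled substrate the strong base may abstract the proton at the stereogenic α-carbon (loss of configuration or a 1,2-acyl shift) or degrade the polyene, with no later chance to repurify. The fallback moves the ring closure ahead of the fragment union and ends with a neutral deprotection. It sets out from 22: Dieckmann closure (LiHMDS, THF, −78 °C) should give (5S)-4-hydroxy-5-[(2E,4E,6E)-7-iodo-2,6-dimethylhepta-2,4,6-trien-1-yl]-3-methylfuran-2(5H)-one F3, whose enantiopurity can be checked and raised by crystallisation at this simple stage. Mitsunobu etherification (2-(trimethylsilyl)ethanol, PPh3, DIAD, THF) should give (5S)-5-[(2E,4E,6E)-7-iodo-2,6-dimethylhepta-2,4,6-trien-1-yl]-3-methyl-4-[2-(trimethylsilyl)ethoxy]furan-2(5H)-one F4. Coupling of F4 with 9 under the step-13 conditions should give (5S)-5-[(2E,4E,6E)-9-[5-(furan-3-ylmethyl)furan-3-yl]-2,6-dimethylnona-2,4,6-trien-1-yl]-3-methyl-4-[2-(trimethylsilyl)ethoxy]furan-2(5H)-one F5. TBAF (THF, 0 °C → rt) then removes the silylethyl group, and the route is rejoined at 24.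

Step 2. Acid ionisation of the bis-furyl carbinol may lead to Friedel–Crafts oligomerisation or ring opening of the furans instead of hydride capture. The fallback avoids any carbocation by a base-mediated deoxygenation. It sets out from 4: MnO2 oxidation (CH2Cl2, rt) should give (4-bromofuran-2-yl)(furan-3-yl)methanone F6. Wolff–Kishner reduction (N2H4·H2O, KOH, diethylene glycol, 130 → 190 °C) proceeds through (4-bromofuran-2-yl)(furan-3-yl)methanone hydrazone F7, and the route is rejoined at 5.

**Further compounds**
F1 | step 13 | 2-(furan-3-ylmethyl)-4-vinylfuran | C=Cc1coc(Cc2ccoc2)c1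
F2 | step 13 | 9-{2-[5-(furan-3-ylmethyl)furan-3-yl]ethyl}-9-borabicyclo[3.3.1]nonane | C(Cc1coc(Cc2ccoc2)c1)B1C2CCCC1CCC2
F3 | step 14 | (5S)-4-hydroxy-5-[(2E,4E,6E)-7-iodo-2,6-dimethylhepta-2,4,6-trien-1-yl]-3-methylfuran-2(5H)-one | CC1=C(O)[C@H](C/C(C)=C/C=C/C(C)=C/I)OC1=O
F4 | step 14 | (5S)-5-[(2E,4E,6E)-7-iodo-2,6-dimethylhepta-2,4,6-trien-1-yl]-3-methyl-4-[2-(trimethylsilyl)ethoxy]furan-2(5H)-one | CC1=C(OCC[Si](C)(C)C)[C@H](C/C(C)=C/C=C/C(C)=C/I)OC1=O
F5 | step 14 | (5S)-5-[(2E,4E,6E)-9-[5-(furan-3-ylmethyl)furan-3-yl]-2,6-dimethylnona-2,4,6-trien-1-yl]-3-methyl-4-[2-(trimethylsilyl)ethoxy]furan-2(5H)-one | CC1=C(OCC[Si](C)(C)C)[C@H](C/C(C)=C/C=C/C(C)=C/CCc2coc(Cc3ccoc3)c2)OC1=O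
F6 | step 2 | (4-bromofuran-2-yl)(furan-3-yl)methanone | O=C(c1ccoc1)c1cc(Br)co1
F7 | step 2 | (4-bromofuran-2-yl)(furan-3-yl)methanone hydrazone | NN=C(c1ccoc1)c1cc(Br)co1
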